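**Retrosynthetic overview** (chain carbons C1–C15 from the alkyne CH; ring oxygen between C7 and C12)
1. Target ⇒ bis-silylated enyne 21; the (Z)-enyne comes from Peterson olefination of the C4 aldehyde 17, itself made from the vinyl group of bromo-oxepane 14.
2. Oxepane (the only ring, closed in step 7) ⇒ acyclic (Z)-alkenol 13 by forming the C12–O bond: 7-exo bromoetherification, O7 to C12 and Br to C13, anti across the Z-alkene.
3. 13 ⇒ β-chloro aldehyde 10 + allyl chloride: (Z)-γ-chloroallylboration makes C6–C7 and sets the C6/C7 syn-chlorohydrin.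
4. 10 ⇒ (Z)-hex-3-enal + allyl chloride: the same reaction with the enantiomeric borane makes C9–C10 and sets C9/C10; the vinyl group is then turned into CH2CHO.
5. All six stereocentres are therefore set in three steps (2, 6 and 7).

Assumption: the compound is taken exactly as the SMILES (3Z,6R,7R,9S,10S,12R,13R), and the matched acid in step 7 is TRIP, 3,3′-bis(2,4,6-triisopropylphenyl)-1,1′-binaphthyl-2,2′-diyl hydrogen phosphate (as the enantiomer chosen to deliver 14).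

**Route**

Step 1
Reactants: 1 (3Z)-hex-3-en-1-ol
Product: 2 (3Z)-hex-3-enal
Conditions: Dess–Martin periodinane, NaHCO3, CH2Cl2, 0 °C → rt; used crude
Reagents that add atoms: none
Why: Dess–Martin oxidation of a primary alcohol is fast and, buffered, does not move the β,γ-Z-alkene into conjugation.

Step 2
Reactants: 2 (3Z)-hex-3-enal; 3 3-chloroprop-1-ene (allyl chloride)
Product: 6 (3S,4S,6Z)-3-chloronona-1,6-dien-4-ol, via chloroallylborane 4 (not isolated), via borinate ester 5 (not isolated)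
Conditions: (+)-Ipc2BOMe, LiN(c-C6H11)2, THF/Et2O, −95 °C; BF3·OEt2; then 2, −95 °C; HOCH2CH2NH2, rt
Reagents that add atoms: none
Why: Oehlschlager–Brown (Z)-γ-chloroallylboration: the chair transition state of the Z-borane gives the syn-chlorohydrin, and the Ipc groups from (−)-α-pinene direct attack to the re face (as in Brown allylation), setting 3S,4S (C9, C10 of the target).

Step 3
Reactants: 6 (3S,4S,6Z)-3-chloronona-1,6-dien-4-ol
Product: 7 {[(3S,4S,6Z)-3-chloronona-1,6-dien-4-yl]oxy}tri(propan-2-yl)silane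
Conditions: TIPSOTf, 2,6-lutidine, CH2Cl2, 0 °C
Reagents that add atoms: tri(propan-2-yl)silyl trifluoromethanesulfonate, CC(C)[Si](OS(=O)(=O)C(F)(F)F)(C(C)C)C(C)C
Why: Silyl triflate silylation of a hindered secondary alcohol under non-basic conditions (no epoxide from the chlorohydrin); the bulky silyl group later keeps O10 from attacking the bromiranium ion.

Step 4
Reactants: 7 {[(3S,4S,6Z)-3-chloronona-1,6-dien-4-yl]oxy}tri(propan-2-yl)silane
Product: 9 (3S,4S,6Z)-3-chloro-4-{[tri(propan-2-yl)silyl]oxy}non-6-en-1-ol, via alkylborane 8 (not isolated)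
Conditions: 9-BBN (1.05 equiv), THF, 0 °C → rt; NaBO3·4H2O, THF/H2O, rt
Reagents that add atoms: sodium perborate tetrahydrate, O[B-]1(O)OO[B-](O)(O)OO1.[Na+].[Na+]
Why: Anti-Markovnikov hydroboration–oxidation: 9-BBN adds to the terminal carbon of the monosubstituted alkene much faster than to the hindered Z-disubstituted one, and near-neutral perborate oxidation avoids cyclopropane formation from the γ-chloroalkylborane.

Step 5
Reactants: 9 (3S,4S,6Z)-3-chloro-4-{[tri(propan-2-yl)silyl]oxy}non-6-en-1-ol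
Product: 10 (3S,4S,6Z)-3-chloro-4-{[tri(propan-2-yl)silyl]oxy}non-6-enal
Conditions: Dess–Martin periodinane, CH2Cl2, 0 °C → rt; used at once
Reagents that add atoms: none
Why: Base-free Dess–Martin oxidation gives the β-chloro aldehyde without E1cB loss of HCl.

Step 6
Reactants: 10 (3S,4S,6Z)-3-chloro-4-{[tri(propan-2-yl)silyl]oxy}non-6-enal; 3 3-chloroprop-1-ene (allyl chloride)
Product: 13 (3R,4R,6S,7S,9Z)-3,6-dichloro-7-{[tri(propan-2-yl)silyl]oxy}dodeca-1,9-dien-4-ol, via chloroallylborane 11 (not isolated), via borinate ester 12 (not isolated)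
Conditions: (−)-Ipc2BOMe, LiN(c-C6H11)2, THF/Et2O, −95 °C; BF3·OEt2; then 10, −95 °C; HOCH2CH2NH2, rt
Reagents that add atoms: none
Why: Second (Z)-γ-chloroallylboration, now with Ipc groups from (+)-α-pinene for si-face attack; reagent control sets the syn 3R,4R pair (C6, C7 of the target), and the non-basic conditions at −95 °C tolerate the β-chloro aldehyde.

Step 7
Reactants: 13 (3R,4R,6S,7S,9Z)-3,6-dichloro-7-{[tri(propan-2-yl)silyl]oxy}dodeca-1,9-dien-4-ol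
Product: 14 {[(2R,4S,5S,7R)-2-[(1R)-1-bromopropyl]-5-chloro-7-[(1R)-1-chloroprop-2-en-1-yl]oxepan-4-yl]oxy}tri(propan-2-yl)silane
Conditions: NBS (1.2 equiv), Ph3P=S (10 mol %), the appropriate TRIP enantiomer (10 mol %), toluene/CH2Cl2, −40 °C, dark
Reagents that add atoms: N-bromosuccinimide, BrN1C(=O)CCC1=O
Why: Proposed new method: Lewis-base/chiral-phosphate co-catalysed 7-exo-trig bromoetherification of an acyclic, unactivated (Z)-dialkyl alkenol; Ph3P=S takes Br+ from NBS and passes it to the electron-rich Z-alkene (the vinyl group next to CHCl is deactivated, O10 is blocked by the bulky silyl group), the phosphate ion-pairs with the bromiranium ion and hydrogen-bonds the C7 hydroxyl so that O7 opens C12 anti to bromine through a seven-membered transition state; anti addition across the Z-alkene fixes the 12,13-threo pair and the chiral ion pair selects the face that gives 12R,13R, i.e. the 7,12-trans ring; closest known reaction type: Ph3P=S/chiral phosphoric acid co-catalysed 5-exo and 6-endo bromocycloetherification of alkenols with NBS, not shown for seven-membered rings, Z-dialkyl alkenes or catalyst-controlled diastereoselection in a chiral substrate.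

Step 8
Reactants: 14 {[(2R,4S,5S,7R)-2-[(1R)-1-bromopropyl]-5-chloro-7-[(1R)-1-chloroprop-2-en-1-yl]oxepan-4-yl]oxy}tri(propan-2-yl)silane
Product: 16 (2R,4S,5S,7R)-2-[(1R)-1-bromopropyl]-5-chloro-7-[(1R)-1-chloro-3-hydroxypropyl]-4-{[tri(propan-2-yl)silyl]oxy}oxepane, via alkylborane 15 (not isolated)
Conditions: 9-BBN, THF, 0 °C → rt; NaBO3·4H2O, THF/H2O, rt
Reagents that add atoms: sodium perborate tetrahydrate, O[B-]1(O)OO[B-](O)(O)OO1.[Na+].[Na+]
Why: Anti-Markovnikov hydroboration–oxidation of the only remaining alkene; alkyl bromide, chlorides and the silyl ether are inert to 9-BBN and perborate.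

Step 9
Reactants: 16 (2R,4S,5S,7R)-2-[(1R)-1-bromopropyl]-5-chloro-7-[(1R)-1-chloro-3-hydroxypropyl]-4-{[tri(propan-2-yl)silyl]oxy}oxepane
Product: 17 (2R,4S,5S,7R)-2-[(1R)-1-bromopropyl]-5-chloro-7-[(1R)-1-chloro-3-oxopropyl]-4-{[tri(propan-2-yl)silyl]oxy}oxepane
Conditions: Dess–Martin periodinane, CH2Cl2, 0 °C → rt; used at once
Reagents that add atoms: none
Why: Base-free Dess–Martin oxidation of the primary alcohol to the C4 aldehyde without elimination of the β-chloride.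

Step 10
Reactants: 17 (2R,4S,5S,7R)-2-[(1R)-1-bromopropyl]-5-chloro-7-[(1R)-1-chloro-3-oxopropyl]-4-{[tri(propan-2-yl)silyl]oxy}oxepane; 18 1,3-bis[tri(propan-2-yl)silyl]prop-1-yne
Product: 21 (2R,4S,5S,7R)-2-[(1R)-1-bromopropyl]-5-chloro-7-{(1R,3Z)-1-chloro-6-[tri(propan-2-yl)silyl]hex-3-en-5-yn-1-yl}-4-{[tri(propan-2-yl)silyl]oxy}oxepane, via lithiated propyne 19 (not isolated), via β-silyl alkoxide 20 (not isolated)
Conditions: 18, n-BuLi, THF, −78 → −20 °C; then 17, −78 °C → rt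
Reagents that add atoms: none
Why: Corey–Rücker Peterson olefination: the bulky silyl groups favour the adduct that syn-eliminates to the (Z)-enyne (typically ≥10:1 Z:E), and addition at −78 °C outruns enolisation of the β-chloro aldehyde.

Step 11
Reactants: 21 (2R,4S,5S,7R)-2-[(1R)-1-bromopropyl]-5-chloro-7-{(1R,3Z)-1-chloro-6-[tri(propan-2-yl)silyl]hex-3-en-5-yn-1-yl}-4-{[tri(propan-2-yl)silyl]oxy}oxepane
Product: 22 (2R,4S,5S,7R)-2-[(1R)-1-bromopropyl]-5-chloro-7-[(1R,3Z)-1-chlorohex-3-en-5-yn-1-yl]oxepan-4-ol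
Conditions: Bu4NF (3 equiv), AcOH (3 equiv), THF, 0 °C → rt
Reagents that add atoms: none
Why: Fluoride desilylation of both the silyl ether and the alkynylsilane; the acetic acid buffer keeps the C10 oxygen protonated so the trans-chlorohydrin does not close to an epoxide.

**Compound list**
1 | (3Z)-hex-3-en-1-ol | OCC/C=C\CC | starting material
2 | (3Z)-hex-3-enal | O=CC/C=C\CC | intermediate
3 | 3-chloroprop-1-ene (allyl chloride) | C=CCCl | starting material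
4 | [(2Z)-3-chloroprop-2-en-1-yl]bis(isopinocampheyl)borane, Ipc from (−)-α-pinene | Cl/C=C\CB([C@H]1C[C@H]2C[C@H](C2(C)C)[C@@H]1C)[C@H]1C[C@H]2C[C@H](C2(C)C)[C@@H]1C | intermediate
5 | (3S,4S,6Z)-3-chloronona-1,6-dien-4-yl bis(isopinocampheyl)borinate, Ipc from (−)-α-pinene | C=C[C@H](Cl)[C@@H](OB([C@H]1C[C@H]2C[C@H](C2(C)C)[C@@H]1C)[C@H]1C[C@H]2C[C@H](C2(C)C)[C@@H]1C)C/C=C\CC | intermediate
6 | (3S,4S,6Z)-3-chloronona-1,6-dien-4-ol | C=C[C@H](Cl)[C@@H](O)C/C=C\CC | intermediate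
7 | {[(3S,4S,6Z)-3-chloronona-1,6-dien-4-yl]oxy}tri(propan-2-yl)silane | C=C[C@H](Cl)[C@@H](O[Si](C(C)C)(C(C)C)C(C)C)C/C=C\CC | intermediate
8 | 9-[(3S,4S,6Z)-3-chloro-4-{[tri(propan-2-yl)silyl]oxy}non-6-en-1-yl]-9-borabicyclo[3.3.1]nonane | C1CCC2CCCC1B2CC[C@H](Cl)[C@@H](O[Si](C(C)C)(C(C)C)C(C)C)C/C=C\CC | intermediate
9 | (3S,4S,6Z)-3-chloro-4-{[tri(propan-2-yl)silyl]oxy}non-6-en-1-ol | OCC[C@H](Cl)[C@@H](O[Si](C(C)C)(C(C)C)C(C)C)C/C=C\CC | intermediate
10 | (3S,4S,6Z)-3-chloro-4-{[tri(propan-2-yl)silyl]oxy}non-6-enal | O=CC[C@H](Cl)[C@@H](O[Si](C(C)C)(C(C)C)C(C)C)C/C=C\CC | intermediate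
11 | [(2Z)-3-chloroprop-2-en-1-yl]bis(isopinocampheyl)borane, Ipc from (+)-α-pinene | Cl/C=C\CB([C@@H]1C[C@@H]2C[C@@H](C2(C)C)[C@H]1C)[C@@H]1C[C@@H]2C[C@@H](C2(C)C)[C@H]1C | intermediate
12 | (3R,4R,6S,7S,9Z)-3,6-dichloro-7-{[tri(propan-2-yl)silyl]oxy}dodeca-1,9-dien-4-yl bis(isopinocampheyl)borinate, Ipc from (+)-α-pinene | C=C[C@@H](Cl)[C@H](OB([C@@H]1C[C@@H]2C[C@@H](C2(C)C)[C@H]1C)[C@@H]1C[C@@H]2C[C@@H](C2(C)C)[C@H]1C)C[C@H](Cl)[C@@H](O[Si](C(C)C)(C(C)C)C(C)C)C/C=C\CC | intermediate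
13 | (3R,4R,6S,7S,9Z)-3,6-dichloro-7-{[tri(propan-2-yl)silyl]oxy}dodeca-1,9-dien-4-ol | C=C[C@@H](Cl)[C@H](O)C[C@H](Cl)[C@@H](O[Si](C(C)C)(C(C)C)C(C)C)C/C=C\CC | intermediate
14 | {[(2R,4S,5S,7R)-2-[(1R)-1-bromopropyl]-5-chloro-7-[(1R)-1-chloroprop-2-en-1-yl]oxepan-4-yl]oxy}tri(propan-2-yl)silane | C=C[C@@H](Cl)[C@H]1C[C@H](Cl)[C@@H](O[Si](C(C)C)(C(C)C)C(C)C)C[C@H]([C@H](Br)CC)O1 | intermediate
15 | (2R,4S,5S,7R)-7-[(1R)-3-(9-borabicyclo[3.3.1]nonan-9-yl)-1-chloropropyl]-2-[(1R)-1-bromopropyl]-5-chloro-4-{[tri(propan-2-yl)silyl]oxy}oxepane | C1CCC2CCCC1B2CC[C@@H](Cl)[C@H]1C[C@H](Cl)[C@@H](O[Si](C(C)C)(C(C)C)C(C)C)C[C@H]([C@H](Br)CC)O1 | intermediate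
16 | (2R,4S,5S,7R)-2-[(1R)-1-bromopropyl]-5-chloro-7-[(1R)-1-chloro-3-hydroxypropyl]-4-{[tri(propan-2-yl)silyl]oxy}oxepane | OCC[C@@H](Cl)[C@H]1C[C@H](Cl)[C@@H](O[Si](C(C)C)(C(C)C)C(C)C)C[C@H]([C@H](Br)CC)O1 | intermediate
17 | (2R,4S,5S,7R)-2-[(1R)-1-bromopropyl]-5-chloro-7-[(1R)-1-chloro-3-oxopropyl]-4-{[tri(propan-2-yl)silyl]oxy}oxepane | O=CC[C@@H](Cl)[C@H]1C[C@H](Cl)[C@@H](O[Si](C(C)C)(C(C)C)C(C)C)C[C@H]([C@H](Br)CC)O1 | intermediate
18 | 1,3-bis[tri(propan-2-yl)silyl]prop-1-yne | CC(C)[Si](C(C)C)(C(C)C)CC#C[Si](C(C)C)(C(C)C)C(C)C | starting material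
19 | {1,3-bis[tri(propan-2-yl)silyl]prop-2-yn-1-yl}lithium | [Li]C([Si](C(C)C)(C(C)C)C(C)C)C#C[Si](C(C)C)(C(C)C)C(C)C | intermediate
20 | lithium alkoxide from addition of 19 to the aldehyde of 17 (C4 oxido, C3 silyl; the two new centres are not defined) | [Li]OC(C[C@@H](Cl)[C@H]1C[C@H](Cl)[C@@H](O[Si](C(C)C)(C(C)C)C(C)C)C[C@H]([C@H](Br)CC)O1)C(C#C[Si](C(C)C)(C(C)C)C(C)C)[Si](C(C)C)(C(C)C)C(C)C | intermediate
21 | (2R,4S,5S,7R)-2-[(1R)-1-bromopropyl]-5-chloro-7-{(1R,3Z)-1-chloro-6-[tri(propan-2-yl)silyl]hex-3-en-5-yn-1-yl}-4-{[tri(propan-2-yl)silyl]oxy}oxepane | CC(C)[Si](C(C)C)(C(C)C)C#C/C=C\C[C@@H](Cl)[C@H]1C[C@H](Cl)[C@@H](O[Si](C(C)C)(C(C)C)C(C)C)C[C@H]([C@H](Br)CC)O1 | intermediate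
22 | (2R,4S,5S,7R)-2-[(1R)-1-bromopropyl]-5-chloro-7-[(1R,3Z)-1-chlorohex-3-en-5-yn-1-yl]oxepan-4-ol | C#C/C=C\C[C@@H](Cl)[C@H]1C[C@H](Cl)[C@@H](O)C[C@H]([C@H](Br)CC)O1 | target

**Step count and risks**

Total steps: 11. Longest linear sequence: 11 (1 → 22).

Step 7 (the proposed new bromoetherification) is the most likely to fail: 8-endo closure, attack by the silyl ether oxygen, or the wrong alkene face would each divert material. The fallback uses known chemistry, sets out from 13 and comes back at 14. m-CPBA epoxidises only the electron-rich Z-alkene and gives the wanted cis-epoxy alcohol F1 together with its oxirane diastereomer F2, which is removed by chromatography. Camphorsulfonic acid in CH2Cl2 closes the ring by 7-exo opening of F1 at C12 with inversion to give the 13-hydroxy oxepane F3. Mitsunobu inversion (4-nitrobenzoic acid, PPh3, DIAD) gives the 4-nitrobenzoate F4, and K2CO3/MeOH gives the inverted alcohol F5. CBr4 with P(n-C8H17)3 in toluene at 70 °C then brominates with a second inversion to give 14.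

Step 10 is next: the lithiated propyne is a strong base and the β-chloro aldehyde can lose HCl or enolise. The fallback sets out from 17 and comes back at 21. Stork–Zhao olefination (Ph3P+CH2I I−, NaN(SiMe3)2, THF/DMPU, −78 °C) gives the (Z)-vinyl iodide F6. Sonogashira coupling with ethynyltri(propan-2-yl)silane (PdCl2(PPh3)2, CuI, Et3N) then gives 21.

Step 11 is third: fluoride can turn the freed trans-chlorohydrin into an epoxide or eliminate HBr. The fallback sets out from 21 and comes back at 22. Bu4NF (1 equiv) in THF at −20 °C removes only the alkynyl silyl group to give the terminal alkyne silyl ether F7. HF·pyridine in THF then cleaves the silyl ether under acidic conditions to give 22.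

**Further compounds**
F1 | step 7 | (3R,4R,6S,7S)-3,6-dichloro-8-[(2S,3R)-3-ethyloxiran-2-yl]-7-{[tri(propan-2-yl)silyl]oxy}oct-1-en-4-ol | C=C[C@@H](Cl)[C@H](O)C[C@H](Cl)[C@@H](O[Si](C(C)C)(C(C)C)C(C)C)C[C@@H]1O[C@@H]1CC
F2 | step 7 | (3R,4R,6S,7S)-3,6-dichloro-8-[(2R,3S)-3-ethyloxiran-2-yl]-7-{[tri(propan-2-yl)silyl]oxy}oct-1-en-4-ol | C=C[C@@H](Cl)[C@H](O)C[C@H](Cl)[C@@H](O[Si](C(C)C)(C(C)C)C(C)C)C[C@H]1O[C@H]1CC
F3 | step 7 | (1R)-1-[(2R,4S,5S,7R)-5-chloro-7-[(1R)-1-chloroprop-2-en-1-yl]-4-{[tri(propan-2-yl)silyl]oxy}oxepan-2-yl]propan-1-ol | C=C[C@@H](Cl)[C@H]1C[C@H](Cl)[C@@H](O[Si](C(C)C)(C(C)C)C(C)C)C[C@H]([C@H](O)CC)O1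
F4 | step 7 | (1S)-1-[(2R,4S,5S,7R)-5-chloro-7-[(1R)-1-chloroprop-2-en-1-yl]-4-{[tri(propan-2-yl)silyl]oxy}oxepan-2-yl]propyl 4-nitrobenzoate | C=C[C@@H](Cl)[C@H]1C[C@H](Cl)[C@@H](O[Si](C(C)C)(C(C)C)C(C)C)C[C@H]([C@@H](OC(=O)c2ccc(cc2)[N+](=O)[O-])CC)O1
F5 | step 7 | (1S)-1-[(2R,4S,5S,7R)-5-chloro-7-[(1R)-1-chloroprop-2-en-1-yl]-4-{[tri(propan-2-yl)silyl]oxy}oxepan-2-yl]propan-1-ol | C=C[C@@H](Cl)[C@H]1C[C@H](Cl)[C@@H](O[Si](C(C)C)(C(C)C)C(C)C)C[C@H]([C@@H](O)CC)O1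
F6 | step 10 | (2R,4S,5S,7R)-2-[(1R)-1-bromopropyl]-5-chloro-7-[(1R,3Z)-1-chloro-4-iodobut-3-en-1-yl]-4-{[tri(propan-2-yl)silyl]oxy}oxepane | I/C=C\C[C@@H](Cl)[C@H]1C[C@H](Cl)[C@@H](O[Si](C(C)C)(C(C)C)C(C)C)C[C@H]([C@H](Br)CC)O1
F7 | step 11 | (2R,4S,5S,7R)-2-[(1R)-1-bromopropyl]-5-chloro-7-[(1R,3Z)-1-chlorohex-3-en-5-yn-1-yl]-4-{[tri(propan-2-yl)silyl]oxy}oxepane | C#C/C=C\C[C@@H](Cl)[C@H]1C[C@H](Cl)[C@@H](O[Si](C(C)C)(C(C)C)C(C)C)C[C@H]([C@H](Br)CC)O1
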